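Ring B of this ent-labdane is closed at the C9–C10 bond. The key step exploits the fact that quaternary C10 is one end of the ring A C5=C10 double bond of β-cyclocitral, which is allylic to C6: Ireland–Claisen rearrangement of a δ-lactone bearing its ring oxygen on C6 breaks C6–O, forms C9–C10, closes ring B and hands the C6 configuration on to C10 in a single operation. The precursor is the trans-4-silyloxy-6-(2,6,6-trimethylcyclohexenyl)oxan-2-one 8, reached by asymmetric allylation, acrylate ring-closing metathesis and conjugate borylation. The resulting C11 carboxyl then directs the C5=C6 hydrogenation and is grown into the side chain.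

Key step: step 6

Remark: the target is read as the hydrogen malonate of ent-copalol (5R,9R,10R), and labdane numbering is used for ring and chain atoms (C8 carries the methylidene, C9 the side chain C11–C16, C10 the angular methyl C20).

Step 1
Reactants: 1 β-cyclocitral (2,6,6-trimethylcyclohex-1-ene-1-carbaldehyde)
Product: 3 (1R)-1-(2,6,6-trimethylcyclohex-1-en-1-yl)but-3-en-1-ol, via diisopinocampheylborinate 2 (not isolated)
Conditions: (+)-Ipc2BOMe [from (−)-α-pinene], allylMgBr, Et2O, 0 °C → rt; then 1, −78 °C → rt; then NaOH, H2O2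
Reagents that add atoms: allylmagnesium bromide, C=CC[Mg]Br
Why: Brown allylboration through a closed chair transition state; the borane derived from (−)-α-pinene should add allyl to the Re face of the aldehyde (its antipode gives S alcohols from aryl and alkenyl aldehydes), which sets C6 as R.

Step 2
Reactants: 3 (1R)-1-(2,6,6-trimethylcyclohex-1-en-1-yl)but-3-en-1-ol
Product: 4 (1R)-1-(2,6,6-trimethylcyclohex-1-en-1-yl)but-3-en-1-yl prop-2-enoate
Conditions: acryloyl chloride, Et3N, DMAP (cat.), CH2Cl2, 0 °C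
Reagents that add atoms: acryloyl chloride, C=CC(=O)Cl
Why: O-acylation (esterification) of the secondary allylic alcohol under mild base, which leaves the stereocentre untouched.

Step 3
Reactants: 4 (1R)-1-(2,6,6-trimethylcyclohex-1-en-1-yl)but-3-en-1-yl prop-2-enoate
Product: 5 (6R)-6-(2,6,6-trimethylcyclohex-1-en-1-yl)-5,6-dihydro-2H-pyran-2-one
Conditions: second-generation Grubbs catalyst RuCl2(=CHPh)(PCy3)(H2IMes) (5 mol%), CH2Cl2 (dilute), 40 °C
Reagents that add atoms: none
Why: Ring-closing metathesis of the terminal alkene with the acrylate gives the six-membered unsaturated lactone with loss of ethene, and the fully substituted ring A alkene is inert to the ruthenium carbene.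

Step 4
Reactants: 5 (6R)-6-(2,6,6-trimethylcyclohex-1-en-1-yl)-5,6-dihydro-2H-pyran-2-one
Product: 7 (4S,6R)-4-hydroxy-6-(2,6,6-trimethylcyclohex-1-en-1-yl)oxan-2-one, via pinacol boronate 6 (not isolated)
Conditions: B2pin2, CuCl (cat.), NaOtBu (cat.), DPEphos (cat.), MeOH, THF, rt; then NaBO3·4H2O, THF/H2O, rt
Reagents that add atoms: sodium perborate, [Na+].[O-]OB=O
Why: Copper-catalysed conjugate borylation in which the boryl–copper species should add to C4 anti to the pseudo-equatorial C6 substituent (axial attack on the half-chair), and perborate oxidation of the C–B bond with retention then gives the trans (4S) alcohol.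

Step 5
Reactants: 7 (4S,6R)-4-hydroxy-6-(2,6,6-trimethylcyclohex-1-en-1-yl)oxan-2-one
Product: 8 (4S,6R)-4-(tert-butyldimethylsilyloxy)-6-(2,6,6-trimethylcyclohex-1-en-1-yl)oxan-2-one
Conditions: TBSCl, imidazole, DMF, rt
Reagents that add atoms: tert-butyldimethylsilyl chloride, CC(C)(C)[Si](C)(C)Cl
Why: Silyl ether formation with a weak base, which cannot trigger β-elimination of the C4 oxygen, gives the trans lactone whose silyloxy group will lie on the face away from ring A in the rearrangement.

Step 6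
Reactants: 8 (4S,6R)-4-(tert-butyldimethylsilyloxy)-6-(2,6,6-trimethylcyclohex-1-en-1-yl)oxan-2-one
Product: 11 (1R,2S,8aS)-2-(tert-butyldimethylsilyloxy)-5,5,8a-trimethyl-1,2,3,5,6,7,8,8a-octahydronaphthalene-1-carboxylic acid, via silyl ketene acetal 9 (not isolated), via trimethylsilyl ester 10 (not isolated)
Conditions: LiN(iPr)2 (LDA), Me3SiCl/Et3N (in situ quench), THF, −78 °C → rt; volatiles removed; toluene (Et3N), 110 °C, sealed; then aq. citric acid
Reagents that add atoms: none
Why: Ireland–Claisen rearrangement: in situ O-silylation of the lactone enolate gives cyclic ketene acetal 9, whose six atoms C9=C11–O–C6–C5=C10 reorganise suprafacially in a [3,3] shift, so that C6–O breaks as C9–C10 forms and silyl ester 10 is hydrolysed on work-up. The closest known reaction type is the enolate Claisen ring contraction of alkenyl-substituted lactones to cycloalkene carboxylic acids. Ring B closes by bond formation between the ketene acetal carbon C9 and the alkene terminus C10 across the lactone, through a boat-shaped, bicyclo[2.2.2]octane-like transition state imposed by the C7–C8 tether. C10 is controlled by the C6 stereocentre, because the new bond enters the alkene face from which the oxygen departs, so (6R) gives the C10 configuration of the target; C9 is controlled by the enforced boat, which places the carboxyl cis to the C8 silyloxy group and trans to the C10 methyl. The step needs O-silylation to outrun β-elimination of the C8 silyloxy group (axial in the resting lactone) and bond formation at a fully substituted alkene carbon. The internal quench at −78 °C, the ring-fixed ketene acetal geometry, the trans lactone and the gain of a carboxyl C=O should secure this.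

Step 7
Reactants: 11 (1R,2S,8aS)-2-(tert-butyldimethylsilyloxy)-5,5,8a-trimethyl-1,2,3,5,6,7,8,8a-octahydronaphthalene-1-carboxylic acid
Product: 12 [(1S,2S,8aS)-2-(tert-butyldimethylsilyloxy)-5,5,8a-trimethyl-1,2,3,5,6,7,8,8a-octahydronaphthalen-1-yl]methanol
Conditions: LiAlH4, THF, 0 → 50 °C
Reagents that add atoms: none
Why: Hydride reduction of the carboxylic acid to the primary alcohol (C11), to which the silyl ether and the trisubstituted alkene are inert.

Step 8
Reactants: 12 [(1S,2S,8aS)-2-(tert-butyldimethylsilyloxy)-5,5,8a-trimethyl-1,2,3,5,6,7,8,8a-octahydronaphthalen-1-yl]methanol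
Product: 13 [(1S,2S,4aR,8aR)-2-(tert-butyldimethylsilyloxy)-5,5,8a-trimethyldecahydronaphthalen-1-yl]methanol
Conditions: [Ir(cod)(PCy3)(py)]PF6 (10 mol%), H2 (1 atm), CH2Cl2, rt
Reagents that add atoms: none
Why: Hydroxyl-directed homogeneous hydrogenation: the axial C9 hydroxymethyl group, which lies on the face opposite the C10 methyl, should bind the cationic iridium and deliver hydrogen to C5 on that face, giving the trans-decalin (5R).

Step 9
Reactants: 13 [(1S,2S,4aR,8aR)-2-(tert-butyldimethylsilyloxy)-5,5,8a-trimethyldecahydronaphthalen-1-yl]methanol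
Product: 14 (1R,2S,4aR,8aR)-2-(tert-butyldimethylsilyloxy)-5,5,8a-trimethyldecahydronaphthalene-1-carbaldehyde
Conditions: Dess–Martin periodinane, CH2Cl2, rt
Reagents that add atoms: none
Why: Dess–Martin oxidation stops at the aldehyde under non-basic conditions, so the β-silyloxy aldehyde should neither eliminate nor epimerise.

Step 10
Reactants: 14 (1R,2S,4aR,8aR)-2-(tert-butyldimethylsilyloxy)-5,5,8a-trimethyldecahydronaphthalene-1-carbaldehyde
Product: 15 tert-butyl{[(1R,2S,4aR,8aR)-1-ethenyl-5,5,8a-trimethyldecahydronaphthalen-2-yl]oxy}dimethylsilane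
Conditions: Ph3PCH3Br, KN(SiMe3)2, THF, −78 → 0 °C
Reagents that add atoms: methyltriphenylphosphonium bromide, C[P+](c1ccccc1)(c1ccccc1)c1ccccc1.[Br-]
Why: Wittig methylenation of the aldehyde; the equatorial C8–O bond is not aligned for elimination from the exocyclic enolate, and any epimerisation at C9 would be harmless because that centre is equilibrated in step 15.

Step 11
Reactants: 16 ethyl acetoacetate (ethyl 3-oxobutanoate)
Product: 17 ethyl (2E)-3-{[(trifluoromethyl)sulfonyl]oxy}but-2-enoate
Conditions: Tf2O, aq. Me4NOH, hexanes, 5 °C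
Reagents that add atoms: trifluoromethanesulfonic anhydride, O=S(=O)(OS(=O)(=O)C(F)(F)F)C(F)(F)F
Why: O-Triflation of the acetoacetate enolate: with the non-chelating tetramethylammonium counter-ion the open enolate is trapped, which should give the E enol triflate (triflate trans to the ester).

Step 12
Reactants: 15 tert-butyl{[(1R,2S,4aR,8aR)-1-ethenyl-5,5,8a-trimethyldecahydronaphthalen-2-yl]oxy}dimethylsilane; 17 ethyl (2E)-3-{[(trifluoromethyl)sulfonyl]oxy}but-2-enoate
Product: 19 ethyl (2E)-5-[(1R,2S,4aR,8aR)-2-(tert-butyldimethylsilyloxy)-5,5,8a-trimethyldecahydronaphthalen-1-yl]-3-methylpent-2-enoate, via alkylborane 18 (not isolated)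
Conditions: 9-BBN-H, THF, 0 °C → rt; then 17, PdCl2(dppf) (5 mol%), aq. K3PO4, DMF, 50 °C
Reagents that add atoms: none
Why: Anti-Markovnikov hydroboration of the monosubstituted alkene puts boron on C12, and B-alkyl Suzuki–Miyaura coupling with the enol triflate proceeds with retention of alkene geometry, so the C12–C13 bond and the (13E)-enoate arise in one flask.

Step 13
Reactants: 19 ethyl (2E)-5-[(1R,2S,4aR,8aR)-2-(tert-butyldimethylsilyloxy)-5,5,8a-trimethyldecahydronaphthalen-1-yl]-3-methylpent-2-enoate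
Product: 20 ethyl (2E)-5-[(1R,2S,4aR,8aR)-2-hydroxy-5,5,8a-trimethyldecahydronaphthalen-1-yl]-3-methylpent-2-enoate
Conditions: 48% aq. HF, MeCN, rt
Reagents that add atoms: none
Why: Fluoride-driven cleavage of the silyl ether (desilylation) under acidic conditions that the ethyl ester and the trisubstituted enoate tolerate.

Step 14
Reactants: 20 ethyl (2E)-5-[(1R,2S,4aR,8aR)-2-hydroxy-5,5,8a-trimethyldecahydronaphthalen-1-yl]-3-methylpent-2-enoate
Product: 21 ethyl (2E)-3-methyl-5-[(1R,4aR,8aR)-5,5,8a-trimethyl-2-oxodecahydronaphthalen-1-yl]pent-2-enoate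
Conditions: Dess–Martin periodinane, CH2Cl2, rt
Reagents that add atoms: none
Why: Dess–Martin oxidation of the secondary alcohol gives the C8 ketone without touching the enoate.

Step 15
Reactants: 21 ethyl (2E)-3-methyl-5-[(1R,4aR,8aR)-5,5,8a-trimethyl-2-oxodecahydronaphthalen-1-yl]pent-2-enoate
Product: 22 ethyl (2E)-3-methyl-5-[(1S,4aR,8aR)-5,5,8a-trimethyl-2-oxodecahydronaphthalen-1-yl]pent-2-enoate
Conditions: NaOEt (0.2 equiv), EtOH, 0 °C → rt
Reagents that add atoms: none
Why: Base-mediated epimerisation through the C8 enolate should move the axial C9 side chain to the equatorial position, cis to the C10 methyl as in the target, which is the more stable arrangement of a 2-alkyl trans-decalone.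

Step 16
Reactants: 22 ethyl (2E)-3-methyl-5-[(1S,4aR,8aR)-5,5,8a-trimethyl-2-oxodecahydronaphthalen-1-yl]pent-2-enoate
Product: 23 ethyl (2E)-3-methyl-5-[(1R,4aR,8aR)-5,5,8a-trimethyl-2-methylidenedecahydronaphthalen-1-yl]pent-2-enoate
Conditions: Zn, CH2Br2, TiCl4, THF, −40 → 5 °C (pre-formed reagent); then 22, CH2Cl2, 0 °C → rt
Reagents that add atoms: dibromomethane, BrCBr
Why: Takai–Lombardo methylenation: the non-basic gem-dizinc/titanium reagent should convert the hindered, enolisable ketone into the exocyclic alkene without epimerising C9 and without attacking the ester.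

Step 17
Reactants: 23 ethyl (2E)-3-methyl-5-[(1R,4aR,8aR)-5,5,8a-trimethyl-2-methylidenedecahydronaphthalen-1-yl]pent-2-enoate
Product: 24 (2E)-3-methyl-5-[(1R,4aR,8aR)-5,5,8a-trimethyl-2-methylidenedecahydronaphthalen-1-yl]pent-2-en-1-ol
Conditions: iBu2AlH (2.5 equiv), CH2Cl2, −78 °C
Reagents that add atoms: none
Why: 1,2-Reduction of the α,β-unsaturated ester by the aluminium hydride at low temperature gives the allylic alcohol and leaves both alkenes untouched.

Step 18
Reactants: 24 (2E)-3-methyl-5-[(1R,4aR,8aR)-5,5,8a-trimethyl-2-methylidenedecahydronaphthalen-1-yl]pent-2-en-1-ol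
Product: 25 3-{[(2E)-3-methyl-5-[(1R,4aR,8aR)-5,5,8a-trimethyl-2-methylidenedecahydronaphthalen-1-yl]pent-2-en-1-yl]oxy}-3-oxopropanoic acid
Conditions: Meldrum's acid (1.1 equiv), toluene, 90 °C
Reagents that add atoms: Meldrum's acid (2,2-dimethyl-1,3-dioxane-4,6-dione), CC1(C)OC(=O)CC(=O)O1
Why: Acylation of the alcohol by Meldrum's acid on heating (ring opening with loss of acetone) gives the malonic half ester directly, so no carboxyl protecting group is needed.

Compound list
1 | β-cyclocitral (2,6,6-trimethylcyclohex-1-ene-1-carbaldehyde) | CC1=C(C=O)C(C)(C)CCC1 | starting material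
2 | (1R)-1-(2,6,6-trimethylcyclohex-1-en-1-yl)but-3-en-1-yl diisopinocampheylborinate | C=CC[C@@H](OB([C@H]1C[C@H]2C[C@@H]([C@@H]1C)C2(C)C)[C@H]1C[C@H]2C[C@@H]([C@@H]1C)C2(C)C)C1=C(C)CCCC1(C)C | intermediate (not isolated)
3 | (1R)-1-(2,6,6-trimethylcyclohex-1-en-1-yl)but-3-en-1-ol | C=CC[C@@H](O)C1=C(C)CCCC1(C)C | intermediate
4 | (1R)-1-(2,6,6-trimethylcyclohex-1-en-1-yl)but-3-en-1-yl prop-2-enoate | C=CC[C@@H](OC(=O)C=C)C1=C(C)CCCC1(C)C | intermediate
5 | (6R)-6-(2,6,6-trimethylcyclohex-1-en-1-yl)-5,6-dihydro-2H-pyran-2-one | O=C1C=CC[C@@H](O1)C2=C(C)CCCC2(C)C | intermediate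
6 | (4S,6R)-4-(4,4,5,5-tetramethyl-1,3,2-dioxaborolan-2-yl)-6-(2,6,6-trimethylcyclohex-1-en-1-yl)oxan-2-one | O=C1C[C@@H](B2OC(C)(C)C(C)(C)O2)C[C@@H](O1)C3=C(C)CCCC3(C)C | intermediate (not isolated)
7 | (4S,6R)-4-hydroxy-6-(2,6,6-trimethylcyclohex-1-en-1-yl)oxan-2-one (trans) | O=C1C[C@@H](O)C[C@@H](O1)C2=C(C)CCCC2(C)C | intermediate
8 | (4S,6R)-4-(tert-butyldimethylsilyloxy)-6-(2,6,6-trimethylcyclohex-1-en-1-yl)oxan-2-one (trans; precursor of the key step) | O=C1C[C@@H](O[Si](C)(C)C(C)(C)C)C[C@@H](O1)C2=C(C)CCCC2(C)C | intermediate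
9 | (4S,6R)-4-(tert-butyldimethylsilyloxy)-2-(trimethylsilyloxy)-6-(2,6,6-trimethylcyclohex-1-en-1-yl)-5,6-dihydro-4H-pyran | C[Si](C)(C)OC1=C[C@@H](O[Si](C)(C)C(C)(C)C)C[C@@H](O1)C2=C(C)CCCC2(C)C | intermediate (not isolated)
10 | trimethylsilyl (1R,2S,8aS)-2-(tert-butyldimethylsilyloxy)-5,5,8a-trimethyl-1,2,3,5,6,7,8,8a-octahydronaphthalene-1-carboxylate | CC(C)(C)[Si](C)(C)O[C@H]1CC=C2C(C)(C)CCC[C@@]2(C)[C@H]1C(=O)O[Si](C)(C)C | intermediate (not isolated)
11 | (1R,2S,8aS)-2-(tert-butyldimethylsilyloxy)-5,5,8a-trimethyl-1,2,3,5,6,7,8,8a-octahydronaphthalene-1-carboxylic acid (labdane numbering: 8-silyloxy, C5=C6, C9 carboxyl trans to the C10 methyl) | CC(C)(C)[Si](C)(C)O[C@H]1CC=C2C(C)(C)CCC[C@@]2(C)[C@H]1C(O)=O | intermediate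
12 | [(1S,2S,8aS)-2-(tert-butyldimethylsilyloxy)-5,5,8a-trimethyl-1,2,3,5,6,7,8,8a-octahydronaphthalen-1-yl]methanol | CC(C)(C)[Si](C)(C)O[C@H]1CC=C2C(C)(C)CCC[C@@]2(C)[C@H]1CO | intermediate
13 | [(1S,2S,4aR,8aR)-2-(tert-butyldimethylsilyloxy)-5,5,8a-trimethyldecahydronaphthalen-1-yl]methanol (trans-decalin) | CC(C)(C)[Si](C)(C)O[C@H]1CC[C@@H]2C(C)(C)CCC[C@@]2(C)[C@H]1CO | intermediate
14 | (1R,2S,4aR,8aR)-2-(tert-butyldimethylsilyloxy)-5,5,8a-trimethyldecahydronaphthalene-1-carbaldehyde | CC(C)(C)[Si](C)(C)O[C@H]1CC[C@@H]2C(C)(C)CCC[C@@]2(C)[C@H]1C=O | intermediate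
15 | tert-butyl{[(1R,2S,4aR,8aR)-1-ethenyl-5,5,8a-trimethyldecahydronaphthalen-2-yl]oxy}dimethylsilane | CC(C)(C)[Si](C)(C)O[C@H]1CC[C@@H]2C(C)(C)CCC[C@@]2(C)[C@H]1C=C | intermediate
16 | ethyl acetoacetate (ethyl 3-oxobutanoate) | CCOC(=O)CC(C)=O | starting material
17 | ethyl (2E)-3-{[(trifluoromethyl)sulfonyl]oxy}but-2-enoate | CCOC(=O)/C=C(\C)OS(=O)(=O)C(F)(F)F | intermediate
18 | 9-{2-[(1R,2S,4aR,8aR)-2-(tert-butyldimethylsilyloxy)-5,5,8a-trimethyldecahydronaphthalen-1-yl]ethyl}-9-borabicyclo[3.3.1]nonane | CC(C)(C)[Si](C)(C)O[C@H]1CC[C@@H]2C(C)(C)CCC[C@@]2(C)[C@H]1CCB1C2CCCC1CCC2 | intermediate (not isolated)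
19 | ethyl (2E)-5-[(1R,2S,4aR,8aR)-2-(tert-butyldimethylsilyloxy)-5,5,8a-trimethyldecahydronaphthalen-1-yl]-3-methylpent-2-enoate | CC(C)(C)[Si](C)(C)O[C@H]1CC[C@@H]2C(C)(C)CCC[C@@]2(C)[C@H]1CC/C(C)=C/C(=O)OCC | intermediate
20 | ethyl (2E)-5-[(1R,2S,4aR,8aR)-2-hydroxy-5,5,8a-trimethyldecahydronaphthalen-1-yl]-3-methylpent-2-enoate | O[C@H]1CC[C@@H]2C(C)(C)CCC[C@@]2(C)[C@H]1CC/C(C)=C/C(=O)OCC | intermediate
21 | ethyl (2E)-3-methyl-5-[(1R,4aR,8aR)-5,5,8a-trimethyl-2-oxodecahydronaphthalen-1-yl]pent-2-enoate (side chain trans to the C10 methyl) | O=C1CC[C@@H]2C(C)(C)CCC[C@@]2(C)[C@H]1CC/C(C)=C/C(=O)OCC | intermediate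
22 | ethyl (2E)-3-methyl-5-[(1S,4aR,8aR)-5,5,8a-trimethyl-2-oxodecahydronaphthalen-1-yl]pent-2-enoate (side chain cis to the C10 methyl) | O=C1CC[C@@H]2C(C)(C)CCC[C@@]2(C)[C@@H]1CC/C(C)=C/C(=O)OCC | intermediate
23 | ethyl (2E)-3-methyl-5-[(1R,4aR,8aR)-5,5,8a-trimethyl-2-methylidenedecahydronaphthalen-1-yl]pent-2-enoate | C=C1CC[C@@H]2C(C)(C)CCC[C@@]2(C)[C@@H]1CC/C(C)=C/C(=O)OCC | intermediate
24 | (2E)-3-methyl-5-[(1R,4aR,8aR)-5,5,8a-trimethyl-2-methylidenedecahydronaphthalen-1-yl]pent-2-en-1-ol (ent-copalol) | C=C1CC[C@@H]2C(C)(C)CCC[C@@]2(C)[C@@H]1CC/C(C)=C/CO | intermediate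
25 | 3-{[(2E)-3-methyl-5-[(1R,4aR,8aR)-5,5,8a-trimethyl-2-methylidenedecahydronaphthalen-1-yl]pent-2-en-1-yl]oxy}-3-oxopropanoic acid | C=C1CC[C@@H]2C(C)(C)CCC[C@@]2(C)[C@@H]1CC/C(C)=C/COC(=O)CC(=O)O | target

Total step count: 18 (17 in the main line and one for fragment 17).
Longest linear sequence: 17 steps (steps 1–10 and 12–18, from 1 to 25).

Steps most likely to fail

Step 6. The lithium enolate of 8 may expel the C8 silyloxy group, which sits axial and antiperiplanar to the enolate in the resting lactone, before oxygen is silylated; the rearrangement then never starts. The fallback removes the leaving group instead of outrunning it. It sets out from hydroxy lactone 7, which is deprotonated twice with LiN(iPr)2 at −78 °C to the alkoxide–enolate (an oxide cannot be expelled, the Fráter–Seebach principle). Both oxygens are then silylated with Me3SiCl to give the bis(trimethylsilyl) ketene acetal F1. Heating in toluene should rearrange it to the silyl ester F2, and mild aqueous acid frees the hydroxy acid F3. Silylation with TBSOTf and 2,6-lutidine gives the bis-silyl derivative F4, whose silyl ester alone is cleaved by K2CO3 in aqueous methanol. The route is rejoined at acid 11.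

Step 8. The iridium catalyst may reduce the hindered C5=C6 bond without face control, or not at all, if the hydroxymethyl group binds poorly beside the neighbouring silyl ether; a cis-fused decalin would then form. The fallback sets out from 12 and returns at 13 by hydrogen-atom-transfer reduction (Mn(dpm)3, PhSiH3, tBuOOH, iPrOH). A hydrogen atom adds first to C6 and then to the tertiary C5 radical, a stepwise path that should favour the more stable trans-fused ring system whatever the directing group does. No compound outside the list arises (entry F0).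

Step 12. Slow transmetalation of the alkylborane, or hydrolysis of the vinylogous acyl triflate by the aqueous base, may leave the C12–C13 bond unmade. The fallback builds the chain by carbonyl olefination instead; it sets out from aldehyde 14 and returns at enoate 19, bypassing 15, 17 and 18. Wittig reaction with 1-(triphenylphosphoranylidene)propan-2-one in toluene at 90 °C should give the enone F5. Hydrogenation over Pd/C saturates C11=C12 to the methyl ketone F6. Horner–Wadsworth–Emmons reaction with triethyl phosphonoacetate and NaH then gives 19, the E isomer being expected to predominate and the Z isomer to be removed by chromatography.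

Further compounds
F1 | step 6 | (4S,6R)-2,4-bis(trimethylsilyloxy)-6-(2,6,6-trimethylcyclohex-1-en-1-yl)-5,6-dihydro-4H-pyran | C[Si](C)(C)OC1=C[C@@H](O[Si](C)(C)C)C[C@@H](O1)C2=C(C)CCCC2(C)C
F2 | step 6 | trimethylsilyl (1R,2S,8aS)-5,5,8a-trimethyl-2-(trimethylsilyloxy)-1,2,3,5,6,7,8,8a-octahydronaphthalene-1-carboxylate | C[Si](C)(C)O[C@H]1CC=C2C(C)(C)CCC[C@@]2(C)[C@H]1C(=O)O[Si](C)(C)C
F3 | step 6 | (1R,2S,8aS)-2-hydroxy-5,5,8a-trimethyl-1,2,3,5,6,7,8,8a-octahydronaphthalene-1-carboxylic acid | O[C@H]1CC=C2C(C)(C)CCC[C@@]2(C)[C@H]1C(O)=O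
F4 | step 6 | tert-butyldimethylsilyl (1R,2S,8aS)-2-(tert-butyldimethylsilyloxy)-5,5,8a-trimethyl-1,2,3,5,6,7,8,8a-octahydronaphthalene-1-carboxylate | CC(C)(C)[Si](C)(C)O[C@H]1CC=C2C(C)(C)CCC[C@@]2(C)[C@H]1C(=O)O[Si](C)(C)C(C)(C)C
F0 | step 8 | none | none
F5 | step 12 | (3E)-4-[(1R,2S,4aR,8aR)-2-(tert-butyldimethylsilyloxy)-5,5,8a-trimethyldecahydronaphthalen-1-yl]but-3-en-2-one | CC(C)(C)[Si](C)(C)O[C@H]1CC[C@@H]2C(C)(C)CCC[C@@]2(C)[C@H]1/C=C/C(C)=O
F6 | step 12 | 4-[(1R,2S,4aR,8aR)-2-(tert-butyldimethylsilyloxy)-5,5,8a-trimethyldecahydronaphthalen-1-yl]butan-2-one | CC(C)(C)[Si](C)(C)O[C@H]1CC[C@@H]2C(C)(C)CCC[C@@]2(C)[C@H]1CCC(C)=O
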